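## Retrosynthetic overview
1. The last step is a neutral hydrogenolysis of one benzyl ether and one benzyl ester. Just before it, a dioxolane that masks the ring A ketone is hydrolysed.
2. Cutting the depside C(=O)–O bond gives a ring A acid (2-OBn, 4-OMe, ketal-masked 2-oxoheptyl) and a ring B phenol (benzyl 4-hydroxy-2-methoxy-6-(2-oxoheptyl)benzoate).
3. The key disconnection in each half is ArCH2–C(=O)C5H11. It leads to the extended ester enolate of an O-protected methyl orsellinate and the Weinreb amide of hexanoic acid, joined by an intermolecular crossed Claisen-type condensation.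
4. Both toluates come from methyl orsellinate by complementary regioselective O-alkylation (4-OMe then 2-OBn for ring A, 4-OBn then 2-OMe for ring B).
5. Both benzene rings are bought intact in methyl orsellinate and no carbocycle is built. The only ring formed is the temporary dioxolane (step 5), opened again in step 14.

Assumption: the SMILES holds no stereocentre and no stereogenic double bond, so the target is achiral and no stereocontrol is needed.

## Route

Step 1
Reactants: 1 hexanoyl chloride; 2 N,O-dimethylhydroxylamine hydrochloride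
Product: 4 N-methoxy-N-methylhexanamide, via free N,O-dimethylhydroxylamine 3 (not isolated)
Conditions: K2CO3 (2.5 equiv), CH2Cl2/H2O 1:1, 0 °C to rt, 2 h
Reagents that add atoms: none
Why: In this Schotten–Baumann N-acylation, K2CO3 frees the amine, which attacks the acid chloride far faster than water does, and the amide formed is inert to the mild base.

Step 2
Reactants: 5 methyl 2,4-dihydroxy-6-methylbenzoate (methyl orsellinate)
Product: 6 methyl 2-hydroxy-4-methoxy-6-methylbenzoate
Conditions: MeI (1.05 equiv), K2CO3 (1.1 equiv), acetone, reflux, 6 h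
Reagents that add atoms: iodomethane, CI
Why: This Williamson ether synthesis is regioselective because the 2-OH is tied up in a hydrogen bond to the ester carbonyl, so one equivalent of MeI finds only the free, more acidic 4-OH.

Step 3
Reactants: 6 methyl 2-hydroxy-4-methoxy-6-methylbenzoate
Product: 7 methyl 2-(benzyloxy)-4-methoxy-6-methylbenzoate
Conditions: BnBr (1.3 equiv), K2CO3 (2.5 equiv), DMF, 60 °C, 12 h
Reagents that add atoms: benzyl bromide, BrCc1ccccc1
Why: A Williamson ether synthesis under more forcing conditions overcomes the hydrogen bond of the remaining 2-OH and installs a group that survives strong base yet leaves by hydrogenolysis.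

Step 4
Reactants: 7 methyl 2-(benzyloxy)-4-methoxy-6-methylbenzoate; 4 N-methoxy-N-methylhexanamide
Product: 10 methyl 2-(benzyloxy)-4-methoxy-6-(2-oxoheptyl)benzoate, via benzylic lithium species 8 (not isolated), via lithium hemiaminal adduct 9 (not isolated)
Conditions: LiN(iPr)2 (commercial 2.0 M solution, 1.3 equiv), THF, −78 °C, 7 added dropwise, 20 min; then 4 (1.5 equiv), −78 °C, 45 min; cannulated into ice-cold 1 M HCl
Reagents that add atoms: none
Why: In this crossed Claisen-type condensation, LiN(iPr)2 deprotonates the ortho-methyl group to the extended (vinylogous) ester enolate 8, which adds to the acyl carbon of 4, and the chelated adduct 9 holds until the acid quench, so neither over-addition nor proton exchange with the acidic ketone can occur and no stereocentre remains in 10.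

Step 5
Reactants: 10 methyl 2-(benzyloxy)-4-methoxy-6-(2-oxoheptyl)benzoate
Product: 11 methyl 2-(benzyloxy)-4-methoxy-6-[(2-pentyl-1,3-dioxolan-2-yl)methyl]benzoate
Conditions: Me3SiOCH2CH2OSiMe3 (3 equiv), Me3SiOTf (0.1 equiv), CH2Cl2, −78 to −20 °C, 16 h; pyridine, then aq. NaHCO3
Reagents that add atoms: 1,2-bis(trimethylsilyloxy)ethane, C[Si](C)(C)OCCO[Si](C)(C)C
Why: Noyori ketalisation, driven by formation of the Si–O–Si bond, masks the ketone under cold aprotic conditions and so avoids the hot protic acid that would close the keto ester to an isocoumarin.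

Step 6
Reactants: 11 methyl 2-(benzyloxy)-4-methoxy-6-[(2-pentyl-1,3-dioxolan-2-yl)methyl]benzoate
Product: 13 2-(benzyloxy)-4-methoxy-6-[(2-pentyl-1,3-dioxolan-2-yl)methyl]benzoic acid, via potassium carboxylate 12 (not isolated)
Conditions: KOH (10 equiv), DMSO/H2O 4:1, 100 °C, 6 h; then 1 M HCl to pH 3–4 at 0 °C, immediate extraction into EtOAc, concentrated below 25 °C and used crude within hours
Reagents that add atoms: potassium hydroxide, [K+].[OH-]
Why: Saponification of a di-ortho-substituted benzoate needs poorly solvated hydroxide in hot aqueous DMSO, and the ketal, benzyl ether and aryl methyl ether are all inert to these conditions.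

Step 7
Reactants: 5 methyl 2,4-dihydroxy-6-methylbenzoate
Product: 14 methyl 4-(benzyloxy)-2-hydroxy-6-methylbenzoate
Conditions: BnBr (1.05 equiv), K2CO3 (1.1 equiv), acetone, reflux, 8 h
Reagents that add atoms: benzyl bromide, BrCc1ccccc1
Why: This Williamson ether synthesis shows the same regioselectivity as step 2, because the hydrogen-bonded 2-OH stays untouched with one equivalent of halide.

Step 8
Reactants: 14 methyl 4-(benzyloxy)-2-hydroxy-6-methylbenzoate
Product: 15 methyl 4-(benzyloxy)-2-methoxy-6-methylbenzoate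
Conditions: MeI (3 equiv), K2CO3 (3 equiv), DMF, 40 °C, 16 h
Reagents that add atoms: iodomethane, CI
Why: A Williamson ether synthesis with excess small electrophile in a polar solvent methylates the only remaining, hydrogen-bonded hydroxyl.

Step 9
Reactants: 15 methyl 4-(benzyloxy)-2-methoxy-6-methylbenzoate; 4 N-methoxy-N-methylhexanamide
Product: 18 methyl 4-(benzyloxy)-2-methoxy-6-(2-oxoheptyl)benzoate, via benzylic lithium species 16 (not isolated), via lithium hemiaminal adduct 17 (not isolated)
Conditions: LiN(iPr)2 (commercial 2.0 M solution, 1.3 equiv), THF, −78 °C, 15 added dropwise, 20 min; then 4 (1.5 equiv), −78 °C, 45 min; cannulated into ice-cold 1 M HCl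
Reagents that add atoms: none
Why: This is the same crossed Claisen-type condensation as step 4, in which the extended ester enolate 16 is acylated by 4 and the chelated adduct 17 releases the ketone only on acid quench.

Step 10
Reactants: 18 methyl 4-(benzyloxy)-2-methoxy-6-(2-oxoheptyl)benzoate
Product: 20 4-(benzyloxy)-2-methoxy-6-(2-oxoheptyl)benzoic acid, via potassium carboxylate 19 (not isolated)
Conditions: KOH (6 equiv), EtOH/H2O 1:1, reflux, 4 h; then 1 M HCl to pH 2 at 0 °C, extraction into EtOAc
Reagents that add atoms: potassium hydroxide, [K+].[OH-]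
Why: In this saponification in a water-rich medium, hydroxide converts the ester irreversibly into carboxylate 19, which side-chain enolates can no longer attack, and cold acidification gives the open keto acid rather than its enol lactone.

Step 11
Reactants: 20 4-(benzyloxy)-2-methoxy-6-(2-oxoheptyl)benzoic acid
Product: 21 4-hydroxy-2-methoxy-6-(2-oxoheptyl)benzoic acid
Conditions: H2 (1 atm), 10% Pd/C, EtOAc, rt, 3 h
Reagents that add atoms: none
Why: Catalytic hydrogenolysis cleaves only the benzylic C–O bond, since a dialkyl ketone, an aryl methyl ether and a carboxylic acid are untouched by Pd/C at 1 atm of H2.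

Step 12
Reactants: 21 4-hydroxy-2-methoxy-6-(2-oxoheptyl)benzoic acid
Product: 22 benzyl 4-hydroxy-2-methoxy-6-(2-oxoheptyl)benzoate
Conditions: BnBr (1.05 equiv), KHCO3 (1.2 equiv), DMF, rt to 40 °C, 12 h
Reagents that add atoms: benzyl bromide, BrCc1ccccc1
Why: In this chemoselective SN2 O-alkylation of the carboxylate, KHCO3 deprotonates the carboxylic acid but not the phenol, and because the acyl carbon is never activated the ketone cannot close to an isocoumarin.

Step 13
Reactants: 13 2-(benzyloxy)-4-methoxy-6-[(2-pentyl-1,3-dioxolan-2-yl)methyl]benzoic acid; 22 benzyl 4-hydroxy-2-methoxy-6-(2-oxoheptyl)benzoate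
Product: 24 benzyl 4-({2-(benzyloxy)-4-methoxy-6-[(2-pentyl-1,3-dioxolan-2-yl)methyl]benzoyl}oxy)-2-methoxy-6-(2-oxoheptyl)benzoate, via O-acylisourea 23 (not isolated)
Conditions: 13 (1.1 equiv), DCC (1.3 equiv), DMAP (0.5 equiv), CH2Cl2, 0 °C to rt, 24 h
Reagents that add atoms: none
Why: In this Steglich esterification, DCC turns the hindered acid into O-acylisourea 23, DMAP as nucleophilic catalyst relays the acyl group to the only free hydroxyl of 22, and the ketal keeps the ring A side chain from intercepting the activated acyl group as an enol lactone.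

Step 14
Reactants: 24 benzyl 4-({2-(benzyloxy)-4-methoxy-6-[(2-pentyl-1,3-dioxolan-2-yl)methyl]benzoyl}oxy)-2-methoxy-6-(2-oxoheptyl)benzoate
Product: 25 benzyl 4-{[2-(benzyloxy)-4-methoxy-6-(2-oxoheptyl)benzoyl]oxy}-2-methoxy-6-(2-oxoheptyl)benzoate
Conditions: 1 M HCl/THF 1:4, rt, about 6 h (TLC control); aq. NaHCO3
Reagents that add atoms: water, O
Why: In this acid-catalysed ketal hydrolysis at room temperature, a ketone dioxolane is cleaved far faster than the sterically shielded di-ortho-substituted aryl and benzyl esters.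

Step 15
Reactants: 25 benzyl 4-{[2-(benzyloxy)-4-methoxy-6-(2-oxoheptyl)benzoyl]oxy}-2-methoxy-6-(2-oxoheptyl)benzoate
Product: 26 4-{[2-hydroxy-4-methoxy-6-(2-oxoheptyl)benzoyl]oxy}-2-methoxy-6-(2-oxoheptyl)benzoic acid
Conditions: H2 (1 atm), 10% Pd/C, EtOAc, rt, 2 h; filtration, crystallisation
Reagents that add atoms: none
Why: Global catalytic hydrogenolysis under neutral conditions frees the 2-OH and the CO2H without acid, base or heat, so the depside ester and both keto side chains are left alone, and the product has no stereocentre.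

## Compound list
1 | hexanoyl chloride | CCCCCC(=O)Cl | starting material
2 | N,O-dimethylhydroxylamine hydrochloride | CNOC.Cl | starting material
3 | N,O-dimethylhydroxylamine (free base, not isolated) | CNOC | intermediate
4 | N-methoxy-N-methylhexanamide | CCCCCC(=O)N(C)OC | intermediate
5 | methyl 2,4-dihydroxy-6-methylbenzoate (methyl orsellinate) | COC(=O)c1c(C)cc(O)cc1O | starting material
6 | methyl 2-hydroxy-4-methoxy-6-methylbenzoate | COC(=O)c1c(C)cc(OC)cc1O | intermediate
7 | methyl 2-(benzyloxy)-4-methoxy-6-methylbenzoate | COC(=O)c1c(C)cc(OC)cc1OCc1ccccc1 | intermediate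
8 | [3-(benzyloxy)-5-methoxy-2-(methoxycarbonyl)benzyl]lithium (not isolated) | [Li]Cc1cc(OC)cc(OCc2ccccc2)c1C(=O)OC | intermediate
9 | lithium 1-[3-(benzyloxy)-5-methoxy-2-(methoxycarbonyl)phenyl]-2-[methoxy(methyl)amino]heptan-2-olate (racemic, transient, not isolated) | CCCCCC(O[Li])(Cc1cc(OC)cc(OCc2ccccc2)c1C(=O)OC)N(C)OC | intermediate
10 | methyl 2-(benzyloxy)-4-methoxy-6-(2-oxoheptyl)benzoate | CCCCCC(=O)Cc1cc(OC)cc(OCc2ccccc2)c1C(=O)OC | intermediate
11 | methyl 2-(benzyloxy)-4-methoxy-6-[(2-pentyl-1,3-dioxolan-2-yl)methyl]benzoate | CCCCCC1(Cc2cc(OC)cc(OCc3ccccc3)c2C(=O)OC)OCCO1 | intermediate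
12 | potassium 2-(benzyloxy)-4-methoxy-6-[(2-pentyl-1,3-dioxolan-2-yl)methyl]benzoate (not isolated) | CCCCCC1(Cc2cc(OC)cc(OCc3ccccc3)c2C(=O)[O-])OCCO1.[K+] | intermediate
13 | 2-(benzyloxy)-4-methoxy-6-[(2-pentyl-1,3-dioxolan-2-yl)methyl]benzoic acid | CCCCCC1(Cc2cc(OC)cc(OCc3ccccc3)c2C(=O)O)OCCO1 | intermediate
14 | methyl 4-(benzyloxy)-2-hydroxy-6-methylbenzoate | COC(=O)c1c(C)cc(OCc2ccccc2)cc1O | intermediate
15 | methyl 4-(benzyloxy)-2-methoxy-6-methylbenzoate | COC(=O)c1c(C)cc(OCc2ccccc2)cc1OC | intermediate
16 | [5-(benzyloxy)-3-methoxy-2-(methoxycarbonyl)benzyl]lithium (not isolated) | [Li]Cc1cc(OCc2ccccc2)cc(OC)c1C(=O)OC | intermediate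
17 | lithium 1-[5-(benzyloxy)-3-methoxy-2-(methoxycarbonyl)phenyl]-2-[methoxy(methyl)amino]heptan-2-olate (racemic, transient, not isolated) | CCCCCC(O[Li])(Cc1cc(OCc2ccccc2)cc(OC)c1C(=O)OC)N(C)OC | intermediate
18 | methyl 4-(benzyloxy)-2-methoxy-6-(2-oxoheptyl)benzoate | CCCCCC(=O)Cc1cc(OCc2ccccc2)cc(OC)c1C(=O)OC | intermediate
19 | potassium 4-(benzyloxy)-2-methoxy-6-(2-oxoheptyl)benzoate (not isolated) | CCCCCC(=O)Cc1cc(OCc2ccccc2)cc(OC)c1C(=O)[O-].[K+] | intermediate
20 | 4-(benzyloxy)-2-methoxy-6-(2-oxoheptyl)benzoic acid | CCCCCC(=O)Cc1cc(OCc2ccccc2)cc(OC)c1C(=O)O | intermediate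
21 | 4-hydroxy-2-methoxy-6-(2-oxoheptyl)benzoic acid | CCCCCC(=O)Cc1cc(O)cc(OC)c1C(=O)O | intermediate
22 | benzyl 4-hydroxy-2-methoxy-6-(2-oxoheptyl)benzoate | CCCCCC(=O)Cc1cc(O)cc(OC)c1C(=O)OCc1ccccc1 | intermediate
23 | O-{2-(benzyloxy)-4-methoxy-6-[(2-pentyl-1,3-dioxolan-2-yl)methyl]benzoyl}-N,N'-dicyclohexylisourea (not isolated) | CCCCCC1(Cc2cc(OC)cc(OCc3ccccc3)c2C(=O)OC(=NC2CCCCC2)NC2CCCCC2)OCCO1 | intermediate
24 | benzyl 4-({2-(benzyloxy)-4-methoxy-6-[(2-pentyl-1,3-dioxolan-2-yl)methyl]benzoyl}oxy)-2-methoxy-6-(2-oxoheptyl)benzoate | CCCCCC1(Cc2cc(OC)cc(OCc3ccccc3)c2C(=O)Oc2cc(CC(=O)CCCCC)c(C(=O)OCc3ccccc3)c(OC)c2)OCCO1 | intermediate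
25 | benzyl 4-{[2-(benzyloxy)-4-methoxy-6-(2-oxoheptyl)benzoyl]oxy}-2-methoxy-6-(2-oxoheptyl)benzoate | CCCCCC(=O)Cc1cc(OC)cc(OCc2ccccc2)c1C(=O)Oc1cc(CC(=O)CCCCC)c(C(=O)OCc2ccccc2)c(OC)c1 | intermediate
26 | 4-{[2-hydroxy-4-methoxy-6-(2-oxoheptyl)benzoyl]oxy}-2-methoxy-6-(2-oxoheptyl)benzoic acid (achiral) | CCCCCC(=O)Cc1cc(OC)cc(O)c1C(=O)Oc1cc(CC(=O)CCCCC)c(C(=O)O)c(OC)c1 | target

## Counts
Total step count: 15.
Longest linear sequence: 9 steps (5 → 14 → 15 → 18 → 20 → 21 → 22 → 24 → 25 → 26).

## Three steps most likely to fail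

**Step 4** (the same chemistry recurs in step 9).
- Risk: the basic anion 8 may deprotonate 4 instead of adding to it. It may also attack the ester of unreacted 7, and adduct 9 may close onto the neighbouring ester if it warms.
- Fallback: it sets out from 7 and comes back at 10. Anion 8 is trapped instead by non-enolisable dimethyl carbonate (LiN(iPr)2 2.2 equiv, THF, −78 °C) to give the homophthalate diester methyl 2-(benzyloxy)-4-methoxy-6-(2-methoxy-2-oxoethyl)benzoate F1. Its far more acidic arylacetate CH2 is converted by LiN(SiMe3)2 (2.1 equiv, THF, −78 °C) into the lithium ester enolate F2. This is C-acylated by acid chloride 1 in a classical crossed Claisen acylation to the β-keto diester methyl 2-[3-(benzyloxy)-5-methoxy-2-(methoxycarbonyl)phenyl]-3-oxooctanoate F3. Krapcho dealkoxycarbonylation (LiCl, wet DMSO, 120 °C) then removes only the aliphatic β-keto ester group, spares the hindered aromatic ester and delivers 10.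

**Step 10.**
- Risk: before hydroxide cleaves the hindered ester of 18, a side-chain enolate may close onto it in a Dieckmann-type reaction to a naphthalenediol. Careless acidification may also dehydrate the keto acid.
- Fallback: it sets out from 15, comes back at 20 and bypasses steps 9 and 10. The ester is removed while the molecule is still a plain toluate (KOH, DMSO/H2O, 100 °C), giving potassium 4-(benzyloxy)-2-methoxy-6-methylbenzoate F4 and, after HCl, 4-(benzyloxy)-2-methoxy-6-methylbenzoic acid F5. Double deprotonation (LiN(iPr)2 2.3 equiv, THF, −78 to 0 °C) gives the laterally lithiated lithium carboxylate F6. Its carboxylate can be attacked neither by another anion nor by a later enolate. Acylation with 4 at −78 °C gives the dilithium hemiaminal adduct F7, and a quench into cold 1 M HCl releases 20 directly.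

**Step 13.**
- Risk: acid 13 carries two ortho substituents, one of them with a quaternary ketal carbon, so acyl transfer may lose to N-acylurea formation. The acid may also attack its own ketal on storage.
- Fallback: it sets out from 10, comes back at 25 and bypasses steps 5, 6 and 14. The ketone is never masked. Saponification of 10 (KOH, EtOH/H2O 1:1, reflux) gives potassium 2-(benzyloxy)-4-methoxy-6-(2-oxoheptyl)benzoate F8 and, after cold HCl, the slimmer keto acid 2-(benzyloxy)-4-methoxy-6-(2-oxoheptyl)benzoic acid F9. This is condensed with 22 by DCC in toluene at 0 °C to rt, without any amine base so that enolisation stays slow. The reaction passes through the keto O-acylisourea F10 and gives 25 directly. The price is some loss to enol lactonisation.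

## Further compounds
F1 | step 4 | methyl 2-(benzyloxy)-4-methoxy-6-(2-methoxy-2-oxoethyl)benzoate | COC(=O)Cc1cc(OC)cc(OCc2ccccc2)c1C(=O)OC
F2 | step 4 | lithium ester enolate of F1 (enolate geometry not defined) | COC(O[Li])=Cc1cc(OC)cc(OCc2ccccc2)c1C(=O)OC
F3 | step 4 | methyl 2-[3-(benzyloxy)-5-methoxy-2-(methoxycarbonyl)phenyl]-3-oxooctanoate (racemic, enolisable) | CCCCCC(=O)C(C(=O)OC)c1cc(OC)cc(OCc2ccccc2)c1C(=O)OC
F4 | step 10 | potassium 4-(benzyloxy)-2-methoxy-6-methylbenzoate | Cc1cc(OCc2ccccc2)cc(OC)c1C(=O)[O-].[K+]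
F5 | step 10 | 4-(benzyloxy)-2-methoxy-6-methylbenzoic acid | Cc1cc(OCc2ccccc2)cc(OC)c1C(=O)O
F6 | step 10 | lithium 4-(benzyloxy)-2-(lithiomethyl)-6-methoxybenzoate | [Li]Cc1cc(OCc2ccccc2)cc(OC)c1C(=O)O[Li]
F7 | step 10 | dilithium hemiaminal adduct of F6 and 4 (racemic, transient) | CCCCCC(O[Li])(Cc1cc(OCc2ccccc2)cc(OC)c1C(=O)O[Li])N(C)OC
F8 | step 13 | potassium 2-(benzyloxy)-4-methoxy-6-(2-oxoheptyl)benzoate | CCCCCC(=O)Cc1cc(OC)cc(OCc2ccccc2)c1C(=O)[O-].[K+]
F9 | step 13 | 2-(benzyloxy)-4-methoxy-6-(2-oxoheptyl)benzoic acid | CCCCCC(=O)Cc1cc(OC)cc(OCc2ccccc2)c1C(=O)O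
F10 | step 13 | O-[2-(benzyloxy)-4-methoxy-6-(2-oxoheptyl)benzoyl]-N,N'-dicyclohexylisourea | CCCCCC(=O)Cc1cc(OC)cc(OCc2ccccc2)c1C(=O)OC(=NC1CCCCC1)NC1CCCCC1
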